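The data were computed on assumed constants; noise was put on by code.

By 13 min amber has turned 76.0 % of its Z into X and violet 89.6 %, and I want that share for teal, where Z is again the limiting reagent.

| flask | Z | J | X | time |
|---|---|---|---|---|
| amber | 0.0500 M | 0.125 M |  |  |
| violet | 0.0500 M | 0.190 M |  |  |
| ochre | 0.0500 M | 0.125 M | 0.0150 M |  |
| teal | 0.0500 M | 0.310 M |  | 13 min |

| run | time / min | [X] / M |
|---|---|---|
| amber run | 1.6 | 0.01586 |
| amber run | 3.2 | 0.02361 |
| amber run | 4.9 | 0.02895 |
| amber run | 6.5 | 0.03166 |
| amber run | 8.1 | 0.03475 |
| amber run | 9.8 | 0.03605 |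
| amber run | 11 | 0.03711 |
| amber run | 13 | 0.03801 |
| violet run | 1.6 | 0.02191 |
| violet run | 3.2 | 0.03157 |
| violet run | 4.9 | 0.03737 |
| violet run | 6.5 | 0.03999 |
| violet run | 8.1 | 0.04197 |
| violet run | 9.8 | 0.04318 |
| violet run | 11 | 0.04389 |
| violet run | 13 | 0.04482 |
| ochre run | 1.6 | 0.03095 |
| ochre run | 3.2 | 0.03879 |
| ochre run | 4.9 | 0.04396 |
| ochre run | 6.5 | 0.04728 |
| ochre run | 8.1 | 0.04921 |
| ochre run | 9.8 | 0.05117 |
| ochre run | 11 | 0.05170 |
| ochre run | 13 | 0.05350 |

(standard deviation of a reading: 2 × 10⁻⁴ M)

* the exponent of [J] in the starting rate at the charge of the amber run (at the point where two percent of the Z have become X)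
* X in the teal run at 13 min, as a share of the Z charged

- Overall: Z + J -> X.
- Constant volume, constant temperature.
- A reading of a species includes what of it is bound.
- "The second partner" is J.
- An order is taken over about fifteen percent of the charge, up and down.

Let f be the X made as a fraction of the Z charged, and e the J charged over the Z charged. If the rate goes with Z left times J left, with one J spent per X, this quantity grows at a steady pace:

dose = ln[(e − f)/(e(1 − f))]/(e − 1)

With e at 2.50, amber's first reading gives a dose of 0.164, so a steady pace would reach 1.33 by 13 min. But amber's last reading gives 0.710, about half of that, so the pace falls and the first reading can't be scaled up.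

Perhaps, then, this dose is peculiar to amber's charge. Violet, with more J, has 3.80 for e and gives 0.714 at the same time. I therefore keep the mean, 0.712, as the dose delivered by 13 min, the quantity I carry.

For teal, with u the fraction of Z left, the dose must be solved by going round:

e = 6.20, G = e·exp((e − 1)·dose) = 251
first round, u = (e − 1)/G = 2.07 %
next round, u = (e − 1 + u)/G = 2.08 %

That gives me 97.9 %. My objection stands, though: teal's e lies beyond violet's, so this share is carried over from the two runs, not read from them.

The forecast gives 1 for the exponent of J and 97.9 % for teal, and it reads the falling pace thus: "That points to an activity decaying with clock time".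

The flask gives 1.0 and 94.7 %, which is 3.2 percentage points under the forecast and within the margin.

    Z + J → X + L (2.310 L mol⁻¹ min⁻¹)
    J + L ⇌ JL, settled at all times (686.0 L mol⁻¹)
    2 Z → Xi (0.7080 L mol⁻¹ min⁻¹)

Read back through the same formula, teal's 94.7 % is a dose of 0.534, less than the 0.712 I carried. The simulated teal run without the step in which two Z give Xi reaches 99.9 %, a dose of 1.26, more than 0.712. That step is the main reason for teal's shortfall, taking 5.1 points of the X, 98 % of what is missing.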